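The numbers are germacrane numbers: ring C1–C10, lactone C11–C13, C14 on C10, C15 on C4. The plan rests on one feature. C6, the carbinol carbon of the γ-lactone ring, is also allylic to the C4=C5 bond of the ten-membered ring. The α-methylene lactone is therefore the 1,2-carbo-oxygenation product of a C4=C5–C6=C7 diene. A palladium-catalysed heteroannulation with 2-bromoacrylic acid joins C11 to C7 and the carboxylate oxygen to C6 in one operation. The precursor is an open-chain (E,E)-dienal (C15 as formyl group) that already carries the C8 silyl ether and the C1–C10 epoxide. α-Vinylation and ring-closing metathesis at C2=C3 then close the carbocycle.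

Key step: step 6

Assumption: (S)-2-vinyloxirane is taken as a purchasable enantiopure building block (it is what hydrolytic kinetic resolution of butadiene monoxide delivers).

Step 1
Reactants: 1 (S)-2-vinyloxirane; 2 lithium acetylide–ethylenediamine complex
Product: 3 (3R)-hex-1-en-5-yn-3-ol
Conditions: DMSO–THF, 0 °C to rt; then H2O
Reagents that add atoms: none
Why: SN2 epoxide opening by the hard acetylide without Lewis acid should occur at the unhindered CH2 terminus, so the C8–O stereocentre of 1 is untouched (the descriptor changes only because the priorities change).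

Step 2
Reactants: 3 (3R)-hex-1-en-5-yn-3-ol
Product: 4 (3R)-3-(tert-butyldimethylsilyloxy)hex-1-en-5-yne
Conditions: TBSCl, imidazole, DMF, rt
Reagents that add atoms: tert-butyldimethylsilyl chloride, CC(C)(C)[Si](C)(C)Cl
Why: Imidazole-promoted silyl ether formation installs a bulky, non-coordinating group that palladium cannot ionise and that later serves as the control element at C8.

Step 3
Reactants: 4 (3R)-3-(tert-butyldimethylsilyloxy)hex-1-en-5-yne
Product: 7 (2E,5R)-5-(tert-butyldimethylsilyloxy)-3-methylhepta-2,6-dien-1-ol, via vinylalane 5 (not isolated), via lithium alanate 6 (not isolated)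
Conditions: Me3Al, Cp2ZrCl2 (20 mol %), CH2Cl2, 0 °C to rt; n-BuLi, THF, −78 °C; (CH2O)n, −78 °C to rt; aqueous work-up
Reagents that add atoms: trimethylaluminium, C[Al](C)C; paraformaldehyde (as formaldehyde), C=O
Why: Negishi carboalumination adds methyl and aluminium syn to the alkyne (Al at the terminal carbon) much faster than to the vinyl group, and the alanate attacks formaldehyde with retention, which fixes the (E)-C1=C10 geometry.

Step 4
Reactants: 7 (2E,5R)-5-(tert-butyldimethylsilyloxy)-3-methylhepta-2,6-dien-1-ol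
Product: 8 {(2R,3R)-3-[(2R)-2-(tert-butyldimethylsilyloxy)but-3-en-1-yl]-3-methyloxiran-2-yl}methanol
Conditions: Ti(OiPr)4 (10 mol %), D-(−)-diethyl tartrate (12 mol %), t-BuOOH, 4 Å MS, CH2Cl2, −20 °C
Reagents that add atoms: tert-butyl hydroperoxide, CC(C)(C)OO
Why: Sharpless asymmetric epoxidation is directed by the primary allylic alcohol, leaves the vinyl group alone, and with D-(−)-tartrate should give the (2R,3R)-epoxy alcohol (mirror image of the L-(+)-tartrate outcome on geraniol-type substrates), so C1 and C10 are set by the reagent.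

Step 5
Reactants: 8 epoxy alcohol; 9 (2E,4E)-hexa-2,4-dienal
Product: 10 (2E,4E,6R)-6-(tert-butyldimethylsilyloxy)-7-[(2R,3R)-3-(hydroxymethyl)-2-methyloxiran-2-yl]hepta-2,4-dienal
Conditions: 9 (4 equiv), second-generation Hoveyda–Grubbs catalyst (5 mol %), CH2Cl2, 40 °C
Reagents that add atoms: none
Why: Olefin cross-metathesis should exchange the terminal CH2 of 8 with the distal, more electron-rich double bond of 9 (the enal double bond is far less reactive), and reversibility favours the (E,E)-dienal.

Step 6
Reactants: 10 (E,E)-dienal; 11 2-bromoprop-2-enoic acid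
Product: 13 (2E)-3-[(2R,3S)-3-{(1R)-1-(tert-butyldimethylsilyloxy)-2-[(2R,3R)-3-(hydroxymethyl)-2-methyloxiran-2-yl]ethyl}-4-methylidene-5-oxooxolan-2-yl]prop-2-enal (H6/H7 trans), via oxapalladacycle 12 (not isolated)
Conditions: 11 (1.5 equiv, slow addition), Pd(OAc)2 (10 mol %), P(2-furyl)3 (20 mol %), Ag2CO3 (1 equiv), BHT (cat.), MeCN, 50 °C
Reagents that add atoms: none
Why: Zerovalent palladium inserts into the C–Br bond of the silver salt of 11, the α-carboxyvinylpalladium species adds syn across C6=C7 with carbon going to C7, and the formyl-conjugated π-allylpalladium carboxylate (drawn in its σ-form as 12) collapses by C6–O bond formation and releases zerovalent palladium. The closest known reaction type is the Larock heteroannulation of 1,3-dienes with carboxy-substituted vinylic halides (Heck carbopalladation followed by Tsuji–Trost-type capture). The lactone ring closes in a 5-exo mode at the proximal allyl terminus C6 with C4=C5 left exocyclic, whereas attack at C4 would need a seven-membered ring and would break the enal conjugation. C7 is set by a Felkin–Anh-type approach in which the C8–OTBS bond stands perpendicular and anti to the incoming vinylpalladium with H8 inside, the sense known for carbon nucleophiles adding to γ-silyloxy acceptors, and this gives the 7,8-relationship of the target. C6 is set because halide-free silver conditions keep the carboxylate on palladium, so oxygen is delivered on the palladium-bearing face (net syn addition to an (E)-alkene gives the trans-lactone); in addition, ionisation of the γ-acyloxy enal is reversible and the allyl faces interconvert through the O-bound palladium dienolate, so the system should settle on the more stable 6,7-trans-lactone and the (E)-enal. The step needs regioselectivity for C7 over C4, which the formyl group secures by making C7 the δ-acceptor carbon, and chemoselectivity, which holds because the epoxide is not yet allylic and the C8 silyl ether is no leaving group.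

Step 7
Reactants: 13 lactone enal
Product: 14 (2Z)-2-iodo-3-[(2S,3S)-3-{(1R)-1-(tert-butyldimethylsilyloxy)-2-[(2R,3R)-3-(hydroxymethyl)-2-methyloxiran-2-yl]ethyl}-4-methylidene-5-oxooxolan-2-yl]prop-2-enal (same spatial arrangement as 13)
Conditions: I2, DMAP (cat.), pyridine–CH2Cl2, 0 °C to rt, dark
Reagents that add atoms: iodine, II
Why: α-Iodination by amine addition, iodination and elimination (Morita–Baylis–Hillman-type mechanism) should be productive only at the enal, since C11 carries no hydrogen and any adduct there reverts, and the formyl group stays trans to C6, which places iodine cis to C6.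

Step 8
Reactants: 14 α-iodoenal
Product: 15 (2E)-2-{[(2R,3S)-3-{(1R)-1-(tert-butyldimethylsilyloxy)-2-[(2R,3R)-3-(hydroxymethyl)-2-methyloxiran-2-yl]ethyl}-4-methylidene-5-oxooxolan-2-yl]methylidene}but-3-enal
Conditions: tributyl(vinyl)stannane, Pd2(dba)3 (2.5 mol %), AsPh3 (20 mol %), NMP, rt
Reagents that add atoms: tributyl(vinyl)stannane, C=C[Sn](CCCC)(CCCC)CCCC
Why: Stille coupling of the very reactive α-iodoenal proceeds at room temperature with retention of geometry and faster than ionisation of the allylic lactone, so the new carbon C3 ends up cis to C6.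

Step 9
Reactants: 15 vinyl enal alcohol
Product: 16 dialdehyde, as 15 but with a (2R,3S)-3-formyl-2-methyloxiran-2-yl group
Conditions: Dess–Martin periodinane, NaHCO3, CH2Cl2, 0 °C to rt
Reagents that add atoms: none
Why: Buffered Dess–Martin oxidation converts the only alcohol into the epoxy aldehyde without epimerisation at C1 or opening of the epoxide.

Step 10
Reactants: 16 dialdehyde
Product: 17 metathesis precursor, as 15 but with a (2R,3R)-3-ethenyl-2-methyloxiran-2-yl group
Conditions: Ph3PCH3Br, KN(SiMe3)2, THF, 0 °C; then 16 (1.0 equiv of ylide), −78 °C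
Reagents that add atoms: methyltriphenylphosphonium bromide, C[P+](c1ccccc1)(c1ccccc1)c1ccccc1.[Br-]
Why: In this Wittig methylenation one equivalent of the non-stabilised ylide at −78 °C should be consumed by the far more electrophilic α-oxygenated saturated aldehyde at C2 rather than by the hindered cross-conjugated C15 enal or the lactone.

Step 11
Reactants: 17 metathesis precursor
Product: 18 (1R,2Z,4E,6R,7S,8R,10R)-8-(tert-butyldimethylsilyloxy)-1,10-epoxy-15-oxogermacra-2,4,11(13)-trien-12,6-olide
Conditions: second-generation Hoveyda–Grubbs catalyst (15 mol %), 1,4-benzoquinone (cat.), toluene (0.5 mM), 60 °C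
Reagents that add atoms: none
Why: Ring-closing metathesis joins the only two monosubstituted alkenes, because closure onto the α-methylene group would need a bridgehead alkene or a trans-fused epoxycycloheptene, and with C3 and C6 already cis on C4=C5 the medium ring should favour cis C2=C3.

Step 12
Reactants: 18 macrocyclic silyl ether
Product: 19 (1R,2Z,4E,6R,7R,8R,10R)-1,10-epoxy-8-hydroxy-15-oxogermacra-2,4,11(13)-trien-12,6-olide
Conditions: HF·pyridine, pyridine, THF, 0 °C to rt
Reagents that add atoms: none
Why: Fluoride-driven desilylation buffered with pyridine keeps the vinyl epoxide, the enal and the lactone away from free acid.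

Step 13
Reactants: 20 3-methylfuran-2(5H)-one
Product: 22 4-methoxybenzyl (2Z)-4-hydroxy-2-methylbut-2-enoate, via potassium hydroxyenoate 21 (not isolated)
Conditions: KOH (1.0 equiv), H2O–MeOH, rt; evaporate; 4-methoxybenzyl chloride, n-Bu4NI (cat.), DMF, rt; used at once
Reagents that add atoms: potassium hydroxide, [K+].[OH-]; 4-methoxybenzyl chloride, COc1ccc(CCl)cc1
Why: Saponification followed by SN2 O-alkylation of the carboxylate opens the butenolide without touching the double bond, so the (Z) geometry is inherited from the ring.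

Step 14
Reactants: 22 hydroxy ester
Product: 23 4-methoxybenzyl (2Z)-4-acetoxy-2-methylbut-2-enoate
Conditions: Ac2O, pyridine, DMAP (cat.), CH2Cl2, 0 °C
Reagents that add atoms: acetic anhydride, CC(=O)OC(C)=O
Why: Acetylation of the unhindered primary alcohol should be faster than relactonisation and removes that pathway for good.

Step 15
Reactants: 23 acetoxy ester
Product: 24 (2Z)-4-acetoxy-2-methylbut-2-enoic acid
Conditions: CF3CO2H, anisole, CH2Cl2, 0 °C
Reagents that add atoms: none
Why: Acidolysis of the 4-methoxybenzyl ester proceeds through the stabilised benzyl cation, which anisole traps by Friedel–Crafts alkylation, and leaves the primary acetate and the (Z)-alkene intact.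

Step 16
Reactants: 19 macrocyclic alcohol; 24 (2Z)-4-acetoxy-2-methylbut-2-enoic acid
Product: 26 (1R,2Z,4E,6R,7R,8R,10R)-8-[(2Z)-4-acetoxy-2-methylbut-2-enoyloxy]-1,10-epoxy-15-oxogermacra-2,4,11(13)-trien-12,6-olide, via mixed anhydride 25 (not isolated)
Conditions: 24, 2,4,6-trichlorobenzoyl chloride, Et3N, toluene, rt; then 19, DMAP, toluene, 0 °C to rt
Reagents that add atoms: none
Why: Yamaguchi esterification activates the angelate-type acid as a hindered mixed anhydride that acylates the only hydroxyl group with retention at C8 and at a temperature low enough to disfavour Z-to-E isomerisation.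

Step 17
Reactants: 26 ester aldehyde
Product: 27 target, (1R,2Z,4E,6R,7R,8R,10R)-8-[(2Z)-4-acetoxy-2-methylbut-2-enoyloxy]-1,10-epoxy-15-hydroxygermacra-2,4,11(13)-trien-12,6-olide
Conditions: NaBH4, CeCl3·7H2O, MeOH, −78 °C
Reagents that add atoms: none
Why: Luche reduction delivers hydride 1,2 to the aldehyde much faster than to the α-methylene lactone, the esters or the vinyl epoxide at this temperature.

Compound list
1 | (S)-2-vinyloxirane | C=C[C@H]1CO1 | starting material
2 | lithium acetylide–ethylenediamine complex | [Li]C#C.NCCN | starting material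
3 | (3R)-hex-1-en-5-yn-3-ol | C#CC[C@@H](O)C=C | intermediate
4 | (3R)-3-(tert-butyldimethylsilyloxy)hex-1-en-5-yne | C#CC[C@@H](O[Si](C)(C)C(C)(C)C)C=C | intermediate
5 | dimethyl[(1E,4R)-4-(tert-butyldimethylsilyloxy)-2-methylhexa-1,5-dien-1-yl]alane | C[Al](C)/C=C(\C)C[C@@H](O[Si](C)(C)C(C)(C)C)C=C | intermediate
6 | lithium butyl(dimethyl)[(1E,4R)-4-(tert-butyldimethylsilyloxy)-2-methylhexa-1,5-dien-1-yl]alanate | [Li+].CCCC[Al-](C)(C)/C=C(\C)C[C@@H](O[Si](C)(C)C(C)(C)C)C=C | intermediate
7 | (2E,5R)-5-(tert-butyldimethylsilyloxy)-3-methylhepta-2,6-dien-1-ol | OC/C=C(\C)C[C@@H](O[Si](C)(C)C(C)(C)C)C=C | intermediate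
8 | {(2R,3R)-3-[(2R)-2-(tert-butyldimethylsilyloxy)but-3-en-1-yl]-3-methyloxiran-2-yl}methanol | OC[C@H]1O[C@]1(C)C[C@@H](O[Si](C)(C)C(C)(C)C)C=C | intermediate
9 | (2E,4E)-hexa-2,4-dienal | C/C=C/C=C/C=O | starting material
10 | (2E,4E,6R)-6-(tert-butyldimethylsilyloxy)-7-[(2R,3R)-3-(hydroxymethyl)-2-methyloxiran-2-yl]hepta-2,4-dienal | OC[C@H]1O[C@]1(C)C[C@@H](O[Si](C)(C)C(C)(C)C)/C=C/C=C/C=O | intermediate
11 | 2-bromoprop-2-enoic acid | C=C(Br)C(=O)O | starting material
12 | oxapalladacycle (σ-allyl form, phosphine omitted) | OC[C@H]1O[C@]1(C)C[C@@H](O[Si](C)(C)C(C)(C)C)[C@H]1C(=C)C(=O)O[Pd][C@@H]1/C=C/C=O | intermediate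
13 | trans-lactone (E)-enal (6R,7S,8R,1R,10R) | OC[C@H]1O[C@]1(C)C[C@@H](O[Si](C)(C)C(C)(C)C)[C@H]1C(=C)C(=O)O[C@@H]1/C=C/C=O | intermediate
14 | trans-lactone (Z)-α-iodoenal | OC[C@H]1O[C@]1(C)C[C@@H](O[Si](C)(C)C(C)(C)C)[C@H]1C(=C)C(=O)O[C@@H]1/C=C(\I)C=O | intermediate
15 | trans-lactone α-vinyl enal (C3 cis to C6) | OC[C@H]1O[C@]1(C)C[C@@H](O[Si](C)(C)C(C)(C)C)[C@H]1C(=C)C(=O)O[C@@H]1/C=C(\C=C)C=O | intermediate
16 | epoxy aldehyde/enal dialdehyde | O=C[C@H]1O[C@]1(C)C[C@@H](O[Si](C)(C)C(C)(C)C)[C@H]1C(=C)C(=O)O[C@@H]1/C=C(\C=C)C=O | intermediate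
17 | vinyl epoxide metathesis precursor | C=C[C@H]1O[C@]1(C)C[C@@H](O[Si](C)(C)C(C)(C)C)[C@H]1C(=C)C(=O)O[C@@H]1/C=C(\C=C)C=O | intermediate
18 | 8-O-TBS-1,10-epoxy-15-oxogermacra-2Z,4E,11(13)-trien-12,6-olide | C=C1C(=O)O[C@@H]2/C=C(C=O)\C=C/[C@H]3O[C@]3(C)C[C@@H](O[Si](C)(C)C(C)(C)C)[C@@H]12 | intermediate
19 | 1,10-epoxy-8-hydroxy-15-oxogermacra-2Z,4E,11(13)-trien-12,6-olide | C=C1C(=O)O[C@@H]2/C=C(C=O)\C=C/[C@H]3O[C@]3(C)C[C@@H](O)[C@@H]12 | intermediate
20 | 3-methylfuran-2(5H)-one | CC1=CCOC1=O | starting material
21 | potassium (2Z)-4-hydroxy-2-methylbut-2-enoate | [K+].[O-]C(=O)/C(C)=C\CO | intermediate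
22 | 4-methoxybenzyl (2Z)-4-hydroxy-2-methylbut-2-enoate | COc1ccc(COC(=O)/C(C)=C\CO)cc1 | intermediate
23 | 4-methoxybenzyl (2Z)-4-acetoxy-2-methylbut-2-enoate | COc1ccc(COC(=O)/C(C)=C\COC(C)=O)cc1 | intermediate
24 | (2Z)-4-acetoxy-2-methylbut-2-enoic acid | OC(=O)/C(C)=C\COC(C)=O | intermediate
25 | (2Z)-4-acetoxy-2-methylbut-2-enoic 2,4,6-trichlorobenzoic anhydride | O=C(OC(=O)/C(C)=C\COC(C)=O)c1c(Cl)cc(Cl)cc1Cl | intermediate
26 | 8-O-[(2Z)-4-acetoxy-2-methylbut-2-enoyl]-1,10-epoxy-15-oxogermacra-2Z,4E,11(13)-trien-12,6-olide | C=C1C(=O)O[C@@H]2/C=C(C=O)\C=C/[C@H]3O[C@]3(C)C[C@@H](OC(=O)/C(C)=C\COC(C)=O)[C@@H]12 | intermediate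
27 | CNP0103272.1 | C=C1C(=O)O[C@@H]2/C=C(CO)\C=C/[C@H]3O[C@]3(C)C[C@@H](OC(=O)/C(C)=C\COC(C)=O)[C@@H]12 | target

Total step count: 17. Longest linear sequence: 14 (steps 1–12, 16 and 17).

Steps most likely to fail

1. Step 6. Migratory insertion at the substituted diene terminus may be slow. β-Hydride elimination, self-consumption of 11 or weak facial discrimination by C8 in the (E)-alkene could then take over. The fallback sets out from 8 and relies on allylic 1,3-strain and anti capture instead.
 - Ozonolysis (O3; Me2S) should give (2R)-2-(tert-butyldimethylsilyloxy)-3-[(2R,3R)-3-(hydroxymethyl)-2-methyloxiran-2-yl]propanal F1.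
 - Stork–Zhao olefination (Ph3PCH2I iodide, NaN(SiMe3)2, −78 °C) should give the (Z)-vinyl iodide F2.
 - Heck coupling with acrolein (Pd(OAc)2, Ag2CO3, MeCN) should give the (2E,4Z,6R)-dienal F3.
 - In F3 the cis substituent locks H8 in the alkene plane, so the two faces of C7 are sharply differentiated in the same sense as before.
 - Annulation with 11 under chloride-rich conditions (Pd(OAc)2, n-Bu4NCl, K2CO3, DMF) lets the carboxylate attack the allyl face opposite to palladium. On a (Z)-alkene this again gives the trans-lactone, and the route is rejoined at 13.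

2. Step 11. Oligomerisation may outrun closure of the strained ten-membered ring, or the ring may close with trans C2=C3 geometry. The fallback sets out from 14 and fixes the geometry before ring closure.
 - Dess–Martin oxidation should give the iodoenal epoxy aldehyde F4.
 - Stork–Zhao olefination at −78 °C on the more electrophilic epoxy aldehyde should give the bis(vinyl iodide) F5, with C2=C3 already (Z).
 - Stille–Kelly cyclisation (Me3SnSnMe3, Pd2(dba)3, AsPh3, high dilution, rt to 40 °C) forms the C3–C4 bond and rejoins the route at 18.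

3. Step 5. Turnover at the hindered allylic silyl ether may be slow, and metathesis at the wrong double bond of 9 would shorten the chain by two carbons. The fallback sets out from 8 and builds the dienal two carbons at a time.
 - Cross-metathesis with crotonaldehyde (second-generation Hoveyda–Grubbs catalyst) should give (2E,4R)-4-(tert-butyldimethylsilyloxy)-5-[(2R,3R)-3-(hydroxymethyl)-2-methyloxiran-2-yl]pent-2-enal F6.
 - Wittig homologation with (triphenylphosphoranylidene)acetaldehyde (toluene, 70 °C) rejoins the route at 10.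

Further compounds
F1 | step 6 | (2R)-2-(tert-butyldimethylsilyloxy)-3-[(2R,3R)-3-(hydroxymethyl)-2-methyloxiran-2-yl]propanal | OC[C@H]1O[C@]1(C)C[C@@H](O[Si](C)(C)C(C)(C)C)C=O
F2 | step 6 | {(2R,3R)-3-[(2R,3Z)-2-(tert-butyldimethylsilyloxy)-4-iodobut-3-en-1-yl]-3-methyloxiran-2-yl}methanol | OC[C@H]1O[C@]1(C)C[C@@H](O[Si](C)(C)C(C)(C)C)/C=C\I
F3 | step 6 | (2E,4Z,6R)-6-(tert-butyldimethylsilyloxy)-7-[(2R,3R)-3-(hydroxymethyl)-2-methyloxiran-2-yl]hepta-2,4-dienal | OC[C@H]1O[C@]1(C)C[C@@H](O[Si](C)(C)C(C)(C)C)/C=C\C=C\C=O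
F4 | step 11 | trans-lactone (Z)-α-iodoenal with a (2R,3S)-3-formyl-2-methyloxiran-2-yl group | O=C[C@H]1O[C@]1(C)C[C@@H](O[Si](C)(C)C(C)(C)C)[C@H]1C(=C)C(=O)O[C@@H]1/C=C(\I)C=O
F5 | step 11 | trans-lactone (Z)-α-iodoenal with a (Z)-2-iodoethenyl epoxide | I/C=C\[C@H]1O[C@]1(C)C[C@@H](O[Si](C)(C)C(C)(C)C)[C@H]1C(=C)C(=O)O[C@@H]1/C=C(\I)C=O
F6 | step 5 | (2E,4R)-4-(tert-butyldimethylsilyloxy)-5-[(2R,3R)-3-(hydroxymethyl)-2-methyloxiran-2-yl]pent-2-enal | OC[C@H]1O[C@]1(C)C[C@@H](O[Si](C)(C)C(C)(C)C)/C=C/C=O
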